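# Total synthesis proposal for CNP0077405.3: transannular Reformatsky-type aldol closure of a ten-membered α-bromo-1,6-diketone

## Analysis of the target

1. Atom labels follow halimane numbering, read along the SMILES: C17 (methyl), C8, C7, C6, C5 (tertiary carbinol), C1 (ring-fusion CH), C2, C3 (CHOH), C4 (CMe2), C10 (ketone), C9 (quaternary, C20 methyl), C11, C12, C13=C14, C15 (lactone C=O), C16 (OCH2).
2. The carbocycle is a bicyclo[5.3.0]decane. A cyclopentane (C1–C5) and a cycloheptanone (C1, C5–C10) share the C1–C5 bond, and a CH2CH2 tether on C9 carries a β-substituted butenolide.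
3. The five stereocentres are 1S, 3S, 5S, 8R and 9R. H-1 is anti to 5-OH (trans ring fusion, so 5-OH and the acyl carbon C10 are cis on the cyclopentane). 3-OH is trans to 5-OH. The C17 methyl is cis to the C11 chain and trans to the C20 methyl.
4. The C1/C3/C5 group and the C8/C9 pair are separated by the ketone on one side and by C6–C7 on the other, so neither group readily controls the other.
5. The decisive feature is the unit C5(OH)–C1(H)–C10(=O). It is an aldol whose C–C bond is the bond common to both rings, so a retro-aldol cut opens both rings at once to a cyclodecane-1,6-dione, which is the oxidative cleavage product of a Δ5(10)-octalin.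
6. A second feature makes this cut usable: 3-OH is γ to C10=O but only β to C5=O, so it can tell apart two ketones that are otherwise nearly equivalent, since each is flanked by one quaternary carbon (C9 or C4) and one CH2 (C1 or C6).
7. The sensitive groups are the tertiary β-hydroxy ketone (retro-aldol, dehydration, epimerisable C1) and the butenolide (acidic C16–H, conjugate acceptor).
8. The difficulty lies in the trans-fused aldol flanked by two quaternary carbons, in the constitutional choice between C1–C5 and C6–C10 closure, and in the unusual C17/C20-trans pair at C8/C9.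

## Retrosynthetic reasoning

**C1–C5 (24 ⇒ 21).** The bond shared by both rings is cut in the aldol sense, which removes two rings and two stereocentres (C1, C5) in one move. Plain enolisation of a 1,6-dione could equally lead to closure between C6 and C10. The nucleophile is therefore fixed in advance by a bromine on C1. In the forward direction a two-electron reduction of the C1–Br bond of 21 has to give enolate 22. That enolate must then add across the ring to C5 through a metal chelate that places O-5 and C10 on the same face.

**C1–Br and O–Si (21 ⇒ 20 ⇒ 17).** The bromine is traced back to the hydroxy dione 17. Only C10=O is γ to 3-OH, so only this ketone can close to the hemiketal 18 and lose water to the bridged enol ether 19. The double bond of 19 must point to C1 because C9 is quaternary. An electrophilic bromine source then marks C1. The regiochemical handle therefore costs no extra carbon and no earlier oxidation. Silylation removes the only proton source before the reduction.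

**C5=C10 reconnection (17 ⇒ 16).** The two ketone carbons are joined to a tetrasubstituted alkene. The ten-membered ring, which is hard to close directly, becomes the octalin 16 with only three stereocentres (C3, C8, C9). The forward oxidative cleavage has to take the one electron-rich alkene and leave the electron-poor butenolide.

**C4–C5 (16 ⇒ 15 ⇒ 14).** Ring A is opened at the most hindered bond, between the gem-dimethyl carbon and the alkene. The forward step is an epoxide-initiated cation–olefin closure. The epoxide C–O bond at C3 is not broken, so the configuration of 15 becomes 3S in 16. The C10 cation must lose H-5 to give the Δ5(10) alkene. C3 is set by a catalyst on the distal prenyl alkene of 14, independently of C8/C9. The butenolide is installed before this step, so the chain carries no oxygen that could trap the C10 cation.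

**C12–C13 (14 ⇒ 11 + 12).** An sp3–sp2 cross-coupling joins the complete lactone 12 in one step. The iodide 11 comes from the benzyl ether 9 through the alcohol 10.

**C10–C1 (9 ⇒ 6 + 7).** The homoprenyl chain is coupled to the enol triflate 6. This triflate forms as a single regioisomer from 5, because C9 bears no hydrogen.

**C8–C17 and C9–C20 (5 ⇒ 3), C9–C11 (3 ⇒ 1 + 2).** Both methyl groups are added to the α-substituted enone 3 in one operation. A catalyst sets C8, and the ring then directs the second methyl anti to the first. This order (chain first, C20 last) is what delivers the C17/C20-trans relationship.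

## Alternatives that were turned down

**Alternative 1:** This is the textbook route: an open-chain aldol for the cyclopentane, then a cut at C6–C7.
- Forward key step: ring-closing metathesis of diene A1 with the second-generation Grubbs catalyst to cycloheptene A2, followed by hydrogenation of C6=C7.
- The metathesis forms one unfunctionalised bond and no stereocentre.
- Both vinyl groups sit on fully substituted or neopentyl positions, and the ring has to close trans-fused.
- The C8/C9 pair, with its quaternary centre, would have to be built in an acyclic chain without any ring control.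
- The final hydrogenation has to spare the butenolide.
- The step count rises while the hard problems stay in the precursor.

**Alternative 2:** A 1,2-shift of the ring-fusion bond, with C5 migrating from C10 to C1.
- Forward key step: base-induced semipinacol rearrangement of the cis-decalin-1,5,10-triol 1-mesylate A3, which contracts ring A and expands ring B.
- The constitution is unambiguous, and C1 is set by inversion.
- A3, however, carries six stereocentres, one more than the target.
- It requires a syn dihydroxylation of the shielded tetrasubstituted alkene plus a separate oxygenation of C1.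
- The migrating carbon bears an oxygen, so the C5 alkoxide can trigger a Grob fragmentation in competition with the shift.
- The precursor is therefore more complex than the product.

**Alternative 3:** A cut at C4–C5 on a preformed seven-membered ring.
- Forward key step: Cp2TiCl (trivalent titanium) opens the epoxide of the 2-(epoxyprenyl)cycloheptane-1,3-dione A4, and the tertiary C4 radical adds 5-exo to the C5 carbonyl.
- C1 is stereolabile in A4, which is attractive.
- The enol of a 2-alkyl-1,3-diketone, however, attacks its own epoxide (5-exo O-alkylation) under acid, base or Lewis acid.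
- Both carbonyl groups are 5-exo acceptors.
- Such closures favour the cis ring fusion.
- The substituted cycloheptane-1,3-dione itself costs a ring expansion sequence.

Key step: step 13

Remark: the enantiomeric Shi ketone and the chiral imidazolinium salt are used only as catalysts and are taken as available. The atom labels C1–C20 defined above are kept for all intermediates.

## Steps

Step 1
Reactants: 1 2-iodocyclohex-2-en-1-one; 2 potassium [2-(benzyloxy)ethyl]trifluoroborate
Product: 3 2-[2-(benzyloxy)ethyl]cyclohex-2-en-1-one
Conditions: PdCl2(dppf)·CH2Cl2 (5 mol %), Cs2CO3, toluene/H2O, 80 °C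
Reagents that add atoms: none
Why: Suzuki–Miyaura coupling of a primary alkyltrifluoroborate with an alkenyl iodide; the sp2 C–I bond of the α-iodoenone adds readily to zerovalent palladium and this class of alkoxyethylboron reagent transfers its alkyl group without β-elimination. No stereocentre is formed.

Step 2
Reactants: 3 2-[2-(benzyloxy)ethyl]cyclohex-2-en-1-one
Product: 5 (2R,3R)-2-[2-(benzyloxy)ethyl]-2,3-dimethylcyclohexan-1-one, via magnesium enolate 4 (not isolated)
Conditions: MeMgBr, Cu(OTf)2 (3 mol %), chiral imidazolinium chloride (NHC precursor, 4 mol %), Et2O, −30 °C; then MeI, DMPU, −30 °C → rt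
Reagents that add atoms: methylmagnesium bromide C[Mg]Br; iodomethane CI
Why: Copper-catalysed asymmetric conjugate addition of a Grignard reagent to an α-substituted cyclic enone with enolate trapping; the chiral NHC–copper complex sets C8 (R). The regiodefined enolate 4 is methylated at C9 anti to the new C17 methyl, which puts C20 trans and the C11 chain cis to C17 (9R).

Step 3
Reactants: 5 (2R,3R)-2-[2-(benzyloxy)ethyl]-2,3-dimethylcyclohexan-1-one
Product: 6 (5R,6R)-6-[2-(benzyloxy)ethyl]-5,6-dimethylcyclohex-1-en-1-yl trifluoromethanesulfonate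
Conditions: KHMDS, THF, −78 °C; PhNTf2, −78 → 0 °C; aq. NH4Cl
Reagents that add atoms: N-phenylbis(trifluoromethanesulfonimide) O=S(=O)(N(c1ccccc1)S(=O)(=O)C(F)(F)F)C(F)(F)F
Why: C9 is quaternary, so the ketone can be deprotonated only at C5, and O-sulfonylation gives a single enol triflate. Neither stereocentre is enolisable.

Step 4
Reactants: 6 (5R,6R)-6-[2-(benzyloxy)ethyl]-5,6-dimethylcyclohex-1-en-1-yl trifluoromethanesulfonate; 7 5-bromo-2-methylpent-2-ene
Product: 9 benzyl 2-[(1R,6R)-1,6-dimethyl-2-(4-methylpent-3-en-1-yl)cyclohex-2-en-1-yl]ethyl ether, via Grignard reagent 8 (not isolated)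
Conditions: 7, Mg, THF; then 6, Fe(acac)3 (5 mol %), THF/NMP, −30 → 0 °C
Reagents that add atoms: none
Why: Iron-catalysed Kumada-type coupling of a primary alkyl Grignard reagent with an enol triflate forms C10–C1 faster than β-hydride loss can occur. The benzyl ether and both stereocentres are untouched.

Step 5
Reactants: 9 benzyl 2-[(1R,6R)-1,6-dimethyl-2-(4-methylpent-3-en-1-yl)cyclohex-2-en-1-yl]ethyl ether
Product: 10 2-[(1R,6R)-1,6-dimethyl-2-(4-methylpent-3-en-1-yl)cyclohex-2-en-1-yl]ethan-1-ol
Conditions: Na, NH3(l)/THF, −78 °C; NH4Cl
Reagents that add atoms: none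
Why: Dissolving-metal cleavage of the benzyl ether; isolated trisubstituted alkenes are not reduced under these conditions, whereas catalytic hydrogenolysis would endanger them.

Step 6
Reactants: 10 2-[(1R,6R)-1,6-dimethyl-2-(4-methylpent-3-en-1-yl)cyclohex-2-en-1-yl]ethan-1-ol
Product: 11 (5R,6R)-6-(2-iodoethyl)-5,6-dimethyl-1-(4-methylpent-3-en-1-yl)cyclohex-1-ene
Conditions: I2, PPh3, imidazole, CH2Cl2, 0 °C
Reagents that add atoms: iodine [I][I]
Why: Appel iodination of an unhindered primary alcohol by SN2 displacement of the oxyphosphonium group. The buffered medium leaves the alkenes alone.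

Step 7
Reactants: 11 (5R,6R)-6-(2-iodoethyl)-5,6-dimethyl-1-(4-methylpent-3-en-1-yl)cyclohex-1-ene; 12 4-bromofuran-2(5H)-one
Product: 14 4-{2-[(1R,6R)-1,6-dimethyl-2-(4-methylpent-3-en-1-yl)cyclohex-2-en-1-yl]ethyl}furan-2(5H)-one, via alkylzinc iodide 13 (not isolated)
Conditions: Zn dust, LiCl, THF, 40 °C; then 12, Pd(OAc)2 (2 mol %), SPhos (4 mol %), THF, rt
Reagents that add atoms: none
Why: Negishi coupling; the electron-poor β-bromobutenolide adds quickly to zerovalent palladium and the neutral organozinc reagent does not deprotonate or open the lactone. No acidic proton is present at this stage, and C12–C13 is formed with the whole butenolide in place.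

Step 8
Reactants: 14 4-{2-[(1R,6R)-1,6-dimethyl-2-(4-methylpent-3-en-1-yl)cyclohex-2-en-1-yl]ethyl}furan-2(5H)-one
Product: 15 4-{2-[(1R,6R)-2-{2-[(2S)-3,3-dimethyloxiran-2-yl]ethyl}-1,6-dimethylcyclohex-2-en-1-yl]ethyl}furan-2(5H)-one
Conditions: ent-Shi ketone (L-fructose series, 30 mol %), Oxone, K2CO3, Bu4NHSO4, MeCN/DMM/aq. Na2B4O7–EDTA buffer, 0 °C
Reagents that add atoms: potassium peroxymonosulfate (active part of Oxone) [K+].[O-]S(=O)(=O)OO
Why: Shi epoxidation; the chiral dioxirane sets C3 (S) on the exposed prenyl alkene by catalyst control. The ring alkene is shielded by the quaternary C9, and the butenolide alkene is too electron-poor to react.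

Step 9
Reactants: 15 4-{2-[(1R,6R)-2-{2-[(2S)-3,3-dimethyloxiran-2-yl]ethyl}-1,6-dimethylcyclohex-2-en-1-yl]ethyl}furan-2(5H)-one
Product: 16 4-{2-[(1R,2R,6S)-6-hydroxy-1,2,5,5-tetramethyl-1,2,3,4,5,6,7,8-octahydronaphthalen-1-yl]ethyl}furan-2(5H)-one
Conditions: BF3·OEt2 (2.2 equiv), CH2Cl2, −78 → −40 °C; aq. NaHCO3
Reagents that add atoms: none
Why: Epoxide-initiated cation–olefin cyclisation; the epoxide opens at the tertiary C4, C5 of the ring alkene attacks in a chair-like six-membered closure, and the tertiary C10 cation loses the aligned axial H-5 to give the tetrasubstituted Δ5(10) alkene. The C3–O bond is not broken, so 3S is retained, and the chain offers no nucleophile to the cation.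

Step 10
Reactants: 16 4-{2-[(1R,2R,6S)-6-hydroxy-1,2,5,5-tetramethyl-1,2,3,4,5,6,7,8-octahydronaphthalen-1-yl]ethyl}furan-2(5H)-one
Product: 17 4-{2-[(1R,2R,7S)-7-hydroxy-1,2,6,6-tetramethyl-5,10-dioxocyclodecyl]ethyl}furan-2(5H)-one
Conditions: O3, CH2Cl2/MeOH, Sudan Red 7B, −78 °C; Me2S, −78 °C → rt
Reagents that add atoms: ozone [O-][O+]=O
Why: Ozonolysis of a ring-fusion tetrasubstituted alkene opens the octalin to the cyclodecane-1,6-dione, as known for the parent Δ9,10-octalin. The electrophilic oxidant takes the only electron-rich alkene, the indicator stops the reaction before the butenolide is touched, and C3, C8 and C9 are not affected.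

Step 11
Reactants: 17 4-{2-[(1R,2R,7S)-7-hydroxy-1,2,6,6-tetramethyl-5,10-dioxocyclodecyl]ethyl}furan-2(5H)-one
Product: 20 4-{2-[(1R,2R,7S)-9-bromo-7-hydroxy-1,2,6,6-tetramethyl-5,10-dioxocyclodecyl]ethyl}furan-2(5H)-one (both C1 epimers), via cyclic hemiketal 18 (not isolated), via bridged dihydrofuran 19 (not isolated)
Conditions: PPTS (10 mol %), 4 Å MS, toluene, 50 °C; then NBS, NaHCO3, THF/H2O, 0 °C
Reagents that add atoms: N-bromosuccinimide O=C1CCC(=O)N1Br; water O
Why: A γ-hydroxy ketone closes to a five-membered hemiketal and dehydrates to a 2,3-dihydrofuran; only C10=O is γ to 3-OH, and the double bond can form only toward C1 because C9 is quaternary. Bromohydrin-type addition to this enol ether puts bromine on C1, and the C5 ketone, which enolises far more slowly, is left alone.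

Step 12
Reactants: 20 4-{2-[(1R,2R,7S)-9-bromo-7-hydroxy-1,2,6,6-tetramethyl-5,10-dioxocyclodecyl]ethyl}furan-2(5H)-one (both C1 epimers)
Product: 21 4-{2-[(1R,2R,7S)-9-bromo-1,2,6,6-tetramethyl-5,10-dioxo-7-(trimethylsilyloxy)cyclodecyl]ethyl}furan-2(5H)-one (both C1 epimers)
Conditions: TMSCl, imidazole, CH2Cl2, 0 °C
Reagents that add atoms: chlorotrimethylsilane C[Si](C)(C)Cl
Why: Silylation of the secondary 3-OH drains the ring–chain equilibrium to the open bromo diketone. It also removes the only proton that could quench the enolate of the next step.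

Step 13
Reactants: 21 4-{2-[(1R,2R,7S)-9-bromo-1,2,6,6-tetramethyl-5,10-dioxo-7-(trimethylsilyloxy)cyclodecyl]ethyl}furan-2(5H)-one (both C1 epimers)
Product: 24 4-{2-[(2S,3aS,6R,7R,8aS)-2,3a-dihydroxy-3,3,6,7-tetramethyl-8-oxodecahydroazulen-7-yl]ethyl}furan-2(5H)-one (target; 1S,3S,5S,8R,9R in the atom labels used here), via samarium enolate 22 (not isolated), via silylated aldol 23 (not isolated)
Conditions: SmI2 (2.5 equiv), THF, −78 °C; then 0.5 M HCl, THF, 0 °C
Reagents that add atoms: none
Why: Samarium Reformatsky-type transannular aldol addition. Two single-electron transfers from divalent samarium cleave the C1–Br bond, so both C1 epimers of 21 converge on one trivalent-samarium enolate 22 whose double bond can only be C1=C10; C6, the α-position of the other ketone, is never deprotonated, which secures the constitution (C1–C5 and not C6–C10). The oxophilic metal binds the transannular C5 ketone and C1 adds through a closed six-membered Zimmerman–Traxler-type array; the closest known reactions are the SmI2-induced intramolecular Reformatsky and aldol closures of α-halo carbonyl compounds, medium rings included, and the transannular aldol closure of cyclodecane-1,6-dione to the hydroazulene skeleton. One bond closes two rings, the cyclopentane in a 5-(enolexo)-exo-trig mode and the cycloheptanone in a 7-(enolendo)-exo-trig mode. C1 relative to C5: both oxygens sit on the same metal, which places O-5 and the acyl carbon C10 cis on the new cyclopentane, that is H-1 anti to 5-OH, the trans ring fusion of the target. C5 relative to C3: the OSiMe3 group takes a pseudo-equatorial site next to C4 and the samarium-bound O-5 develops on the opposite face (steric and dipole repulsion), which gives the 1,3-anti diol pattern, while C8 and C9 lie in the four-atom tether and have to tolerate this fold. Chemoselectivity: at −78 °C the α-bromo ketone is reduced much faster than the dialkyl ketone or the butenolide, and no proton source is present. The cold dilute acid quench frees 3-OH from 23 without base, so retro-aldol, C1 epimerisation and dehydration are avoided.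

## Compound list

1 | 2-iodocyclohex-2-en-1-one | O=C1CCCC=C1I | starting material
2 | potassium [2-(benzyloxy)ethyl]trifluoroborate | [K+].F[B-](F)(F)CCOCc1ccccc1 | starting material
3 | 2-[2-(benzyloxy)ethyl]cyclohex-2-en-1-one | O=C1CCCC=C1CCOCc1ccccc1 | intermediate
4 | bromomagnesium enolate (C9=C10) of (3R)-2-[2-(benzyloxy)ethyl]-3-methylcyclohexanone | C[C@@H]1CCCC(O[Mg]Br)=C1CCOCc1ccccc1 | intermediate
5 | (2R,3R)-2-[2-(benzyloxy)ethyl]-2,3-dimethylcyclohexan-1-one | C[C@@H]1CCCC(=O)[C@]1(C)CCOCc1ccccc1 | intermediate
6 | (5R,6R)-6-[2-(benzyloxy)ethyl]-5,6-dimethylcyclohex-1-en-1-yl trifluoromethanesulfonate | C[C@@H]1CCC=C(OS(=O)(=O)C(F)(F)F)[C@]1(C)CCOCc1ccccc1 | intermediate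
7 | 5-bromo-2-methylpent-2-ene | CC(C)=CCCBr | starting material
8 | (4-methylpent-3-en-1-yl)magnesium bromide | CC(C)=CCC[Mg]Br | intermediate
9 | benzyl 2-[(1R,6R)-1,6-dimethyl-2-(4-methylpent-3-en-1-yl)cyclohex-2-en-1-yl]ethyl ether | C[C@@H]1CCC=C(CCC=C(C)C)[C@]1(C)CCOCc1ccccc1 | intermediate
10 | 2-[(1R,6R)-1,6-dimethyl-2-(4-methylpent-3-en-1-yl)cyclohex-2-en-1-yl]ethan-1-ol | C[C@@H]1CCC=C(CCC=C(C)C)[C@]1(C)CCO | intermediate
11 | (5R,6R)-6-(2-iodoethyl)-5,6-dimethyl-1-(4-methylpent-3-en-1-yl)cyclohex-1-ene | C[C@@H]1CCC=C(CCC=C(C)C)[C@]1(C)CCI | intermediate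
12 | 4-bromofuran-2(5H)-one | O=C1C=C(Br)CO1 | starting material
13 | alkylzinc iodide from 11 (C12–ZnI) | C[C@@H]1CCC=C(CCC=C(C)C)[C@]1(C)CC[Zn]I | intermediate
14 | 4-{2-[(1R,6R)-1,6-dimethyl-2-(4-methylpent-3-en-1-yl)cyclohex-2-en-1-yl]ethyl}furan-2(5H)-one | C[C@@H]1CCC=C(CCC=C(C)C)[C@]1(C)CCC1=CC(=O)OC1 | intermediate
15 | 4-{2-[(1R,6R)-2-{2-[(2S)-3,3-dimethyloxiran-2-yl]ethyl}-1,6-dimethylcyclohex-2-en-1-yl]ethyl}furan-2(5H)-one | C[C@@H]1CCC=C(CC[C@@H]2OC2(C)C)[C@]1(C)CCC1=CC(=O)OC1 | intermediate
16 | 4-{2-[(1R,2R,6S)-6-hydroxy-1,2,5,5-tetramethyl-1,2,3,4,5,6,7,8-octahydronaphthalen-1-yl]ethyl}furan-2(5H)-one (Δ5(10)-octalin, 3S) | C[C@@H]1CCC2=C(CC[C@H](O)C2(C)C)[C@]1(C)CCC1=CC(=O)OC1 | intermediate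
17 | 4-{2-[(1R,2R,7S)-7-hydroxy-1,2,6,6-tetramethyl-5,10-dioxocyclodecyl]ethyl}furan-2(5H)-one | C[C@@H]1CCC(=O)C(C)(C)[C@@H](O)CCC(=O)[C@]1(C)CCC1=CC(=O)OC1 | intermediate
18 | cyclic hemiketal of 17 (oxygen bridges C3 and C10, OH on C10, 11-oxabicyclo[6.2.1]undecane core, C10 not defined) | C[C@@H]1CCC(=O)C(C)(C)[C@@H]2CCC(O)(O2)[C@]1(C)CCC1=CC(=O)OC1 | intermediate
19 | bridged 2,3-dihydrofuran (oxygen bridges C3 and C10, enol ether C1=C10, C5 ketone free) | C[C@@H]1CCC(=O)C(C)(C)[C@@H]2CC=C(O2)[C@]1(C)CCC1=CC(=O)OC1 | intermediate
20 | 4-{2-[(1R,2R,7S)-9-bromo-7-hydroxy-1,2,6,6-tetramethyl-5,10-dioxocyclodecyl]ethyl}furan-2(5H)-one (bromine on C1, both epimers) | C[C@@H]1CCC(=O)C(C)(C)[C@@H](O)CC(Br)C(=O)[C@]1(C)CCC1=CC(=O)OC1 | intermediate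
21 | 3-O-trimethylsilyl ether of 20 (both C1 epimers) | C[C@@H]1CCC(=O)C(C)(C)[C@@H](O[Si](C)(C)C)CC(Br)C(=O)[C@]1(C)CCC1=CC(=O)OC1 | intermediate
22 | diiodosamarium enolate (C1=C10–O–SmI2) of the ten-membered diketone | C[C@@H]1CCC(=O)C(C)(C)[C@@H](O[Si](C)(C)C)CC=C(O[Sm](I)I)[C@]1(C)CCC1=CC(=O)OC1 | intermediate
23 | 3-O-trimethylsilyl ether of the target (trans-fused aldol) | C[C@@H]1CC[C@]2(O)[C@H](C[C@H](O[Si](C)(C)C)C2(C)C)C(=O)[C@]1(C)CCC1=CC(=O)OC1 | intermediate
24 | 4-{2-[(2S,3aS,6R,7R,8aS)-2,3a-dihydroxy-3,3,6,7-tetramethyl-8-oxodecahydroazulen-7-yl]ethyl}furan-2(5H)-one (CNP0077405.3) | C[C@@H]1CC[C@]2(O)[C@H](C[C@H](O)C2(C)C)C(=O)[C@]1(C)CCC1=CC(=O)OC1 | target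

## Step count and least certain steps

Total: 13 steps. The longest linear sequence is 13 steps, from 1. Compounds 2, 7 and 12 are bought and enter in steps 1, 4 and 7.

**Step 13 (key step).**
- The samarium enolate may be protonated before it adds, which amounts to net debromination.
- The closure may take the wrong pair of faces if the fold preferred by C8/C9 opposes the one preferred by C3.
- The aldolate may revert during the quench.
- The fallback replaces the anionic, chelate-controlled closure by a cationic, templated one. It sets out from 19, which is isolated after the first half of step 11.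
- TiCl4 in CH2Cl2 at −78 °C activates the C5 ketone, and the enol ether carbon C1 attacks from the face on which C4 hangs from C3. This is an oxa analogue of the π-route to the norbornyl cation.
- The aqueous quench hydrolyses the bridged oxocarbenium ion to the cis-fused C1 epimer of the target F1.
- In F1 the template has already placed 5-OH anti to 3-OH.
- C1, the only epimerisable centre, is then equilibrated with DBU in toluene toward the trans-fused isomer, in which C10 lies cis to the small 5-OH and can accept its hydrogen bond. The fallback returns to the route at 24.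

**Step 11.**
- Dehydration to the strained bridged enol ether may stall.
- The bromo ketone may lose HBr, or may be attacked by 3-OH during handling.
- The fallback makes elimination the intended path and generates the enolate by conjugate reduction. It sets out from 19.
- PhSeCl in THF/H2O gives the α-phenylselanyl ketone F2.
- H2O2/pyridine then gives the (E)-enone F3.
- TMSCl/imidazole gives its silyl ether F4.
- [(Ph3P)CuH]6 in toluene at −40 °C adds hydride to C2, and the copper enolate closes onto C5 (reductive aldol cyclisation). The fallback returns at 23.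
- The more hindered β,β-disubstituted butenolide should react more slowly than the disubstituted enone.

**Step 10.**
- The alkene lies between two quaternary carbons. Oxygen transfer without cleavage, or sluggish attack followed by over-oxidation, is the likely failure.
- The fallback sets out from 16 and uses a different oxidant and mechanism.
- A Schenck ene reaction (O2, tetraphenylporphyrin, visible light, CH2Cl2) gives the two allylic hydroperoxides F5 (5-OOH, Δ1(10)) and F6 (10-OOH, Δ5).
- Acid-induced Hock cleavage (cat. BF3·OEt2, then water) converges both regioisomers on 17.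

**Step 9.**
- The C10 cation may lose a proton from C1 instead of C5. The opened epoxide may also undergo a 1,2-hydride shift before the ring closes.
- The fallback sets out from 15 and changes from kinetic to thermodynamic control of the alkene position.
- The crude mixture, including the Δ1(10) isomer F7, is equilibrated in a separate step (p-TsOH·H2O, benzene, 60 °C) through the same C10 cation to the tetrasubstituted alkene. It returns at 16.

**Step 2.**
- The α-substituent slows the conjugate addition, so low conversion or poor facial selectivity is possible.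
- The fallback sets C8 on the unsubstituted enone and builds C9 afterwards.
- Cyclohex-2-enone is treated with Me2Zn, Cu(OTf)2 and a phosphoramidite ligand. The zinc enolate is then allylated (allyl acetate, Pd(PPh3)4) to trans-2-allyl-3-methylcyclohexanone F8.
- TMSCl/NaI/Et3N gives the more substituted silyl enol ether F9.
- MeLi and then MeI/DMPU methylate C9 anti to C17 to give F10.
- OsO4 (cat.)/NaIO4 shortens the allyl group to the aldehyde F11.
- Reductive etherification (BnOSiMe3, Et3SiH, cat. TMSOTf) returns to the route at 5.

## Further compounds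

F1 | step 13 | cis-fused C1 epimer of the target (1R,3S,5S,8R,9R) | C[C@@H]1CC[C@]2(O)[C@@H](C[C@H](O)C2(C)C)C(=O)[C@]1(C)CCC1=CC(=O)OC1
F2 | step 11 | C1-phenylselanyl derivative of 17 (both C1 epimers) | C[C@@H]1CCC(=O)C(C)(C)[C@@H](O)CC([Se]c2ccccc2)C(=O)[C@]1(C)CCC1=CC(=O)OC1
F3 | step 11 | ten-membered (E)-C1=C2 enone with free 3-OH | C[C@@H]1CCC(=O)C(C)(C)[C@@H](O)/C=C/C(=O)[C@]1(C)CCC1=CC(=O)OC1
F4 | step 11 | 3-O-trimethylsilyl ether of F3 | C[C@@H]1CCC(=O)C(C)(C)[C@@H](O[Si](C)(C)C)/C=C/C(=O)[C@]1(C)CCC1=CC(=O)OC1
F5 | step 10 | 5-hydroperoxy-Δ1(10) isomer from 16 (C5 not defined) | C[C@@H]1CCC2(OO)C(=CC[C@H](O)C2(C)C)[C@]1(C)CCC1=CC(=O)OC1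
F6 | step 10 | 10-hydroperoxy-Δ5(6) isomer from 16 (C10 not defined) | C[C@@H]1CC=C2C(C)(C)[C@@H](O)CCC2(OO)[C@]1(C)CCC1=CC(=O)OC1
F7 | step 9 | Δ1(10) alkene isomer of 16 (C5 not defined) | C[C@@H]1CCC2C(=CC[C@H](O)C2(C)C)[C@]1(C)CCC1=CC(=O)OC1
F8 | step 2 | trans-2-allyl-3-methylcyclohexan-1-one (3R) | C[C@@H]1CCCC(=O)[C@H]1CC=C
F9 | step 2 | (3R)-2-allyl-3-methyl-1-(trimethylsilyloxy)cyclohex-1-ene | C[C@@H]1CCCC(O[Si](C)(C)C)=C1CC=C
F10 | step 2 | (2R,3R)-2-allyl-2,3-dimethylcyclohexan-1-one | C[C@@H]1CCCC(=O)[C@]1(C)CC=C
F11 | step 2 | 2-[(1R,2R)-1,2-dimethyl-6-oxocyclohexyl]acetaldehyde | C[C@@H]1CCCC(=O)[C@]1(C)CC=O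
A1 | alternative 1 | diene for ring-closing metathesis (vinyl on C5 and on C8) | C=C[C@@H](C)[C@@](C)(CCC1=CC(=O)OC1)C(=O)[C@H]1C[C@H](O)C(C)(C)[C@]1(O)C=C
A2 | alternative 1 | 6,7-didehydro derivative of the target | C[C@@H]1C=C[C@]2(O)[C@H](C[C@H](O)C2(C)C)C(=O)[C@]1(C)CCC1=CC(=O)OC1
A3 | alternative 2 | cis-decalin-1,5,10-triol 1-mesylate with free 3-OH | C[C@@H]1CC[C@@]2(O)C(C)(C)[C@@H](O)C[C@H](OS(C)(=O)=O)[C@@]2(O)[C@]1(C)CCC1=CC(=O)OC1
A4 | alternative 3 | 2-(epoxyprenyl)cycloheptane-1,3-dione (C1 labile) | C[C@@H]1CCC(=O)C(C[C@@H]2OC2(C)C)C(=O)[C@]1(C)CCC1=CC(=O)OC1
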